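## The problem

CNP0361212.1 (25) consists of three rings. Ring A is a fully substituted phloroglucinol. Ring B is a dihydropyran fused to it through O1/C8a and C4/C4a, giving a 3-hydroxy-2,2-dimethylchroman. Ring C is a 6-ethyl-4-hydroxy-5-methyl-2H-pyran-2-one joined to C6 of ring A through one methylene carbon.

Ring A carries six different substituents. Its three oxygens (the ether O1 and the free hydroxyls at C5 and C7) and its two carbon substituents (the acyl group at C8 and the methylene at C6) must therefore each be placed by regiocontrol.

There are two stereocentres: C3 of the chroman (S) and C2 of the 2-methylbutanoyl chain (S). They lie on opposite sides of the arene and cannot control each other. The chain centre is best taken from the chiral pool; C3 needs a reagent- or catalyst-controlled reaction.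

Several groups are fragile. The chain centre is alpha to an aryl ketone and can epimerise under strong acid or base. The free acylphloroglucinol is air-sensitive and nucleophilic at carbon. C4 ionises easily under acid, next to the C3 carbinol. The methylene bridge between two enolic rings can be cleaved and redistributed to symmetric dimers.

The feature that opens ring B to a catalytic construction is the C3–C4 bond. C4 is bound to C4a of the arene, and C3 to the quaternary carbon C2, which is tied through O1 to C8a. Both carbons can therefore be traced back to aldehyde carbons of one 2-formylaryl ether. Because C2 is quaternary, the aliphatic aldehyde has no alpha hydrogen. The oxygen that such a union leaves at C4 sits ortho and para to three ring oxygens, where it is easily removed.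

## Retrosynthesis

**Methylene bridge.** The two bonds of the bridging CH2 (C6–CH2 and CH2–C3 of ring C) are cut first. This gives the acylphloroglucinol chroman 17, the pyranone 22 and a one-carbon electrophile. The cut is preferred to building ring C on the arene because both halves are stable, of similar size, and 17 has only one free arene carbon (C6). The forward reaction must keep the one-carbon unit from joining two identical halves. It is therefore fixed on the pyranone as the Mannich base 23, which releases the methylidene dione 24 only when 17 is present.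

**Pyranone.** Ring C of 22 is opened at the lactone C–O bond to the diketo ester 21. The C4–C5 bond of 21 is then cut to the dianion 20 of methyl 3-oxopentanoate (18) and the propanoyl donor 19. Both are commercial, and the forward steps are a dianion acylation and a lactonisation.

**Protecting groups and the acyl group.** 17 is taken back to its tris(benzyl) ether 16, so that one hydrogenolysis frees all three hydroxyls under neutral conditions. The C8–C(=O) bond of 16 is cut to the aryllithium 15, made from bromide 11, and the Weinreb amide 14. This is preferred to a Friedel–Crafts acylation because the bromine marks the position and the stereocentre of (S)-2-methylbutanoic acid (12) never meets a Lewis acid. 14 comes from 12 through the acid chloride 13.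

**Arene functionalisation.** The C8–Br bond of 11 is cut to the tris(benzyl) ether 10, and the C3 benzyl ether of 10 to the alcohol 9. The forward bromination must choose C8 over C6. C8 lies between the ring oxygen and one ether, while C6 lies between two benzyl ethers.

**C4 oxygen.** 9 is traced to the diol 8 and then to the ketol 7. Adding a carbonyl at C4 turns the C3–C4 bond into a ketol bond, which a polarity-reversed aldehyde coupling can make. The forward price is two steps, a borohydride reduction and an ionic deoxygenation.

**Key disconnection.** The C3–C4 bond of 7 is cut to the dialdehyde 6. This removes ring B and the C3 stereocentre in one operation and leaves an achiral aryl ether. The forward reaction must make the aryl aldehyde the acyl anion donor and the alkyl aldehyde the acceptor, and must set C3 by catalyst control.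

**Dialdehyde.** 6 is the oxidation product of the diol 5, which comes from the aldehyde ester 4 by hydride reduction. The O–C bond of 4 is cut to the phenol 2 and ethyl 2-bromo-2-methylpropanoate (3). 2 is the bis(benzyl) ether of 2,4,6-trihydroxybenzaldehyde (1); its third hydroxyl is held back by its hydrogen bond to the formyl group.

## Roads not taken

**Alternative 1: late pyranone annulation.** Ring C would be cut at C4–C5 and O1–C2. In the forward step the arylmethylmalonyl dichloride A2 would C-acylate the enol silane A3; the enol oxygen would then close on the second acyl chloride to give the protected heterodimer A1.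
- Merits: the bridge carbon is attached to the arene before ring C exists, so no symmetric dimer can form. In control of the bridge this road is better than the chosen one.
- Weak points: A2 needs a malonate unit on the most hindered carbon of a hexasubstituted arene. It then needs a double acid chloride formation next to a silyl ether and an epimerisable ketone. This makes a long linear end game on the most valuable intermediate.
- It also leaves ring B and C3 unsolved; they would still need a separate answer.
- Comparison: the chosen plan joins two finished halves in one step, and 17 offers a single free carbon. The pyranone coupling is the known one for this class.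

**Alternative 2: benzannulation of ring A.** Three arene bonds (C4a–C8a, C5–C6 and C8–C8a) would be cut. Heating the cyclobutenone A5 with the siloxyalkyne A6 would give the phenol A4 through a ketene cascade.
- Merits: the three oxygens of A4 are all different (free, benzyl, silyl) and the prenyl group is placed by bond construction. In differentiating the ring oxygens this road is superior.
- Weak points: it builds a benzene ring that the chosen route buys in 1. A5 and A6 each need several steps. C3 is still unset and would require an asymmetric epoxidation and cyclisation afterwards.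
- Comparison: the target needs only O1 to differ from two oxygens that end as identical free hydroxyls. The hydrogen bond in 2 provides that difference in the first step, so the main asset of the benzannulation is more than is needed.

**Alternative 3: acid-mediated epoxide opening.** The O1–C2 bond would be cut. In the forward step the ortho phenol of the (S)-epoxide A8 would open the oxirane at its tertiary carbon under acid (6-endo), giving the chromanol A7 with the C3 configuration carried over from the epoxide.
- Merits: the reaction type is well established for prenyl phenols and the acyl group is in place early. On precedent this road is ahead of the chosen one, and its step count would probably be no higher.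
- Weak points: A8 requires a selective mono-C-prenylation and monobenzylation of an acylphloroglucinol. It also requires an asymmetric epoxidation of a trisubstituted alkene on an oxidation-sensitive, chelated phenol. The closure must then beat the 5-exo mode.
- Comparison: the chosen plan forms ring and stereocentre in one catalytic bond formation, with ring size fixed by the tether and no prenylation mixtures. It pays with two redox corrections (steps 3/4 and 6/7) and an unproven key step, for which a known fallback is given.

Key step: step 5

Assumption: step 5 is written for the enantiomer of the triazolium salt that delivers the (3R) ketol, to be identified in a first screen. The known ketone-acceptor cyclisations do not fix the sense of induction for an aldehyde acceptor. Both enantiomers of the salt are accessible, from the two commercial cis-1-amino-2-indanols.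

## Route

Step 1
Reactants: 1 2,4,6-trihydroxybenzaldehyde
Product: 2 2,4-bis(benzyloxy)-6-hydroxybenzaldehyde
Conditions: BnBr (2.05 equiv), K2CO3, DMF, rt
Reagents that add atoms: benzyl bromide, BrCc1ccccc1
Why: Williamson ether synthesis; the para hydroxyl and one ortho hydroxyl react, while the last ortho hydroxyl is held in a hydrogen bond to the formyl group and stays free with two equivalents of halide and a mild base.

Step 2
Reactants: 2 2,4-bis(benzyloxy)-6-hydroxybenzaldehyde; 3 ethyl 2-bromo-2-methylpropanoate
Product: 4 ethyl 2-[3,5-bis(benzyloxy)-2-formylphenoxy]-2-methylpropanoate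
Conditions: 3 (3 equiv), Cs2CO3, DMF, 60 °C
Reagents that add atoms: none
Why: Williamson O-alkylation of the caesium phenoxide with an ester-activated tertiary bromide, as in aryloxyisobutyrate syntheses; the new ether carbon is quaternary, so no condensation onto the neighbouring aldehyde can follow.

Step 3
Reactants: 4 ethyl 2-[3,5-bis(benzyloxy)-2-formylphenoxy]-2-methylpropanoate
Product: 5 2-[3,5-bis(benzyloxy)-2-(hydroxymethyl)phenoxy]-2-methylpropan-1-ol
Conditions: LiAlH4, THF, 0 °C; H2O, aq. NaOH
Reagents that add atoms: none
Why: hydride reduction of aldehyde and ester to the diol; aryl and benzyl ethers are inert, and the basic work-up protects the acid-labile trialkoxybenzyl alcohol.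

Step 4
Reactants: 5 2-[3,5-bis(benzyloxy)-2-(hydroxymethyl)phenoxy]-2-methylpropan-1-ol
Product: 6 2-[3,5-bis(benzyloxy)-2-formylphenoxy]-2-methylpropanal
Conditions: 2-iodoxybenzoic acid (IBX, 3 equiv), DMSO, rt
Reagents that add atoms: none
Why: IBX oxidation of the benzylic and the neopentyl primary alcohol to aldehydes without over-oxidation under neutral conditions; neither aldehyde can enolise.

Step 5
Reactants: 6 2-[3,5-bis(benzyloxy)-2-formylphenoxy]-2-methylpropanal
Product: 7 (3R)-5,7-bis(benzyloxy)-3-hydroxy-2,2-dimethyl-2,3-dihydro-4H-chromen-4-one
Conditions: cis-2-(pentafluorophenyl)-5a,10b-dihydro-4H,6H-indeno[2,1-b][1,2,4]triazolo[4,3-d][1,4]oxazin-2-ium tetrafluoroborate (C18H11BF9N3O, 10 mol%, whichever enantiomer gives (3R)-7), i-Pr2NEt (8 mol%), toluene, 0 °C → rt; then AcOH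
Reagents that add atoms: none
Why: Proposed new method: the carbene adds to the aryl aldehyde of 6, proton transfer gives the Breslow intermediate (an acyl anion equivalent at the future C4), its nucleophilic carbon attacks the tethered alkyl aldehyde to form C3–C4, and proton transfer with loss of the carbene releases ketol 7. The closest known reaction type is the triazolium-carbene-catalysed intramolecular crossed benzoin reaction of 2-(2-oxoalkoxy)benzaldehydes, which gives 3-alkyl-3-hydroxychroman-4-ones from ketone acceptors; here the acceptor is an aldehyde and the carbinol is secondary. Ring B closes in a 6-exo-trig mode, the attacked C=O lying outside the new ring. C3 is set by the aminoindanol backbone of the catalyst, which shields one face of the Breslow intermediate while its enol O–H hydrogen-bonds to the acceptor oxygen, so one enantioface of the aldehyde is attacked; hydrogen against the bulky CMe2–OAr arm is a larger size difference than the methyl/methylene pair of the known ketone cases. The step needs the aryl aldehyde as donor and the alkyl aldehyde as acceptor: the alkyl aldehyde is alpha-quaternary (slow to form its own Breslow intermediate, no aldol path) and activated by the aryloxy group, the aryl aldehyde is a poor acceptor because of its ortho and para oxygen donors, and the conjugated aryl ketone 7 is the more stable ketol. The step also needs C3 to survive: the base is kept below the catalyst loading, the solvent is non-polar, the reaction is quenched with AcOH at full conversion, and 7, whose carbonyl is a vinylogous carbonate and acidifies C3–H only weakly, is reduced at once in step 6.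

Step 6
Reactants: 7 (3R)-5,7-bis(benzyloxy)-3-hydroxy-2,2-dimethyl-2,3-dihydro-4H-chromen-4-one
Product: 8 (3S)-5,7-bis(benzyloxy)-2,2-dimethyl-3,4-dihydro-2H-chromene-3,4-diol (both C4 epimers)
Conditions: NaBH4, MeOH/THF, 0 °C
Reagents that add atoms: none
Why: borohydride 1,2-reduction removes the enolisable carbonyl and so fixes C3; the C4 configuration does not matter because C4 becomes CH2 in step 7.

Step 7
Reactants: 8 (3S)-5,7-bis(benzyloxy)-2,2-dimethyl-3,4-dihydro-2H-chromene-3,4-diol
Product: 9 (3S)-5,7-bis(benzyloxy)-2,2-dimethyl-3,4-dihydro-2H-chromen-3-ol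
Conditions: Et3SiH (5 equiv), CF3CO2H (3 equiv), CH2Cl2 (dilute), −40 → 0 °C
Reagents that add atoms: none
Why: ionic hydrogenation; the acid ionises only the C4 hydroxyl, whose cation is stabilised by the oxygens at C5, C7 and C8a, and the silane delivers hydride to C4, as in reductions of 4-oxygenated flavan-3-ols; C3 is not touched.

Step 8
Reactants: 9 (3S)-5,7-bis(benzyloxy)-2,2-dimethyl-3,4-dihydro-2H-chromen-3-ol
Product: 10 (3S)-3,5,7-tris(benzyloxy)-2,2-dimethyl-3,4-dihydro-2H-chromene
Conditions: NaH, BnBr, n-Bu4NI (cat.), DMF, 0 °C → rt
Reagents that add atoms: benzyl bromide, BrCc1ccccc1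
Why: Williamson benzylation of the secondary alkoxide; it removes the acidic proton before the lithiation and gives three identical protecting groups that fall in one step.

Step 9
Reactants: 10 (3S)-3,5,7-tris(benzyloxy)-2,2-dimethyl-3,4-dihydro-2H-chromene
Product: 11 (3S)-3,5,7-tris(benzyloxy)-8-bromo-2,2-dimethyl-3,4-dihydro-2H-chromene
Conditions: NBS (1.0 equiv), CH2Cl2, −40 → 0 °C, dark
Reagents that add atoms: N-bromosuccinimide, O=C1CCC(=O)N1Br
Why: electrophilic aromatic bromination; C8, between the ring oxygen and one ether, is more reactive and less crowded than C6 between two benzyl ethers, as is established for 5,7-di-O-benzylflavan-3-ols, and one equivalent at low temperature avoids the dibromide.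

Step 10
Reactants: 12 (S)-2-methylbutanoic acid
Product: 14 (2S)-N-methoxy-N,2-dimethylbutanamide, via acid chloride 13 (not isolated)
Conditions: (COCl)2, DMF (cat.), CH2Cl2, 0 °C → rt; then MeNHOMe·HCl, aq. K2CO3, CH2Cl2, 0 °C
Reagents that add atoms: N,O-dimethylhydroxylamine hydrochloride, CNOC.Cl
Why: acid chloride formation and Schotten–Baumann amidation to the Weinreb amide; an alpha-alkyl acid without an activating alpha substituent keeps its configuration under these conditions.

Step 11
Reactants: 11 (3S)-3,5,7-tris(benzyloxy)-8-bromo-2,2-dimethyl-3,4-dihydro-2H-chromene; 14 (2S)-N-methoxy-N,2-dimethylbutanamide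
Product: 16 (2S)-1-[(3S)-3,5,7-tris(benzyloxy)-2,2-dimethyl-3,4-dihydro-2H-chromen-8-yl]-2-methylbutan-1-one, via 8-lithiochroman 15 (not isolated)
Conditions: n-BuLi, THF, −78 °C; then 14, −78 → −40 °C; 1 M HCl, 0 °C
Reagents that add atoms: none
Why: bromine–lithium exchange followed by Weinreb ketone synthesis; the chelated tetrahedral adduct prevents a second addition and keeps the alpha centre from enolising until the cold acidic quench, so the (S) configuration of 14 should be carried over.

Step 12
Reactants: 16 (2S)-1-[(3S)-3,5,7-tris(benzyloxy)-2,2-dimethyl-3,4-dihydro-2H-chromen-8-yl]-2-methylbutan-1-one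
Product: 17 (2S)-1-[(3S)-3,5,7-trihydroxy-2,2-dimethyl-3,4-dihydro-2H-chromen-8-yl]-2-methylbutan-1-one
Conditions: H2 (1 atm), Pd(OH)2/C, EtOAc/MeOH, rt
Reagents that add atoms: none
Why: hydrogenolysis of the two aryl benzyl ethers and the alkyl benzyl ether; the electron-rich, chelated aryl ketone resists reduction and the neutral medium leaves both stereocentres alone.

Step 13
Reactants: 18 methyl 3-oxopentanoate; 19 N-methoxy-N-methylpropanamide
Product: 21 methyl 4-methyl-3,5-dioxoheptanoate, via keto ester dianion 20 (not isolated)
Conditions: NaH, THF, 0 °C; n-BuLi, 0 °C; then 19, −78 → 0 °C; aq. HCl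
Reagents that add atoms: none
Why: Claisen-type acylation of a beta-keto ester dianion at its more reactive gamma carbon; the Weinreb amide holds the adduct until work-up, so the acidic product does not consume the dianion.

Step 14
Reactants: 21 methyl 4-methyl-3,5-dioxoheptanoate
Product: 22 6-ethyl-4-hydroxy-5-methyl-2H-pyran-2-one
Conditions: DBU, toluene, reflux; aq. HCl
Reagents that add atoms: none
Why: base-induced lactonisation of a 3,5-dioxo ester; the C5 enolate oxygen attacks the ester and methanol is lost to give the 4-hydroxy-2-pyranone.

Step 15
Reactants: 22 6-ethyl-4-hydroxy-5-methyl-2H-pyran-2-one; 17 (2S)-1-[(3S)-3,5,7-trihydroxy-2,2-dimethyl-3,4-dihydro-2H-chromen-8-yl]-2-methylbutan-1-one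
Product: 25 3-{[(3S)-3,5,7-trihydroxy-2,2-dimethyl-8-[(2S)-2-methylbutanoyl]-3,4-dihydro-2H-chromen-6-yl]methyl}-6-ethyl-4-hydroxy-5-methyl-2H-pyran-2-one, via pyranone Mannich base 23 (not isolated), via 3-methylidenepyran-2,4-dione 24 (not isolated)
Conditions: Eschenmoser's salt (1.0 equiv), MeCN, rt; then 17, 50 °C
Reagents that add atoms: Eschenmoser's salt (N,N-dimethylmethyleneiminium iodide), C=[N+](C)C.[I-]
Why: Mannich aminomethylation of the pyranone at C3, loss of dimethylamine to the methylidene dione and Michael-type (Friedel–Crafts) addition of C6 of 17, its only free arene carbon; forming 23 completely before 17 is added keeps the one-carbon unit on the pyranone, and the mild, nearly neutral medium should not epimerise the chelated ketone.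

## Compound list

1 | 2,4,6-trihydroxybenzaldehyde | O=Cc1c(O)cc(O)cc1O | starting material
2 | 2,4-bis(benzyloxy)-6-hydroxybenzaldehyde | O=Cc1c(O)cc(OCc2ccccc2)cc1OCc1ccccc1 | intermediate
3 | ethyl 2-bromo-2-methylpropanoate | CCOC(=O)C(C)(C)Br | starting material
4 | ethyl 2-[3,5-bis(benzyloxy)-2-formylphenoxy]-2-methylpropanoate | CCOC(=O)C(C)(C)Oc1cc(OCc2ccccc2)cc(OCc2ccccc2)c1C=O | intermediate
5 | 2-[3,5-bis(benzyloxy)-2-(hydroxymethyl)phenoxy]-2-methylpropan-1-ol | OCC(C)(C)Oc1cc(OCc2ccccc2)cc(OCc2ccccc2)c1CO | intermediate
6 | 2-[3,5-bis(benzyloxy)-2-formylphenoxy]-2-methylpropanal | O=CC(C)(C)Oc1cc(OCc2ccccc2)cc(OCc2ccccc2)c1C=O | intermediate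
7 | (3R)-5,7-bis(benzyloxy)-3-hydroxy-2,2-dimethyl-2,3-dihydro-4H-chromen-4-one | c1c(OCc2ccccc2)c3c(cc1OCc4ccccc4)OC(C)(C)[C@@H](O)C3=O | intermediate
8 | (3S)-5,7-bis(benzyloxy)-2,2-dimethyl-3,4-dihydro-2H-chromene-3,4-diol (both C4 epimers) | c1c(OCc2ccccc2)c3c(cc1OCc4ccccc4)OC(C)(C)[C@@H](O)C3O | intermediate
9 | (3S)-5,7-bis(benzyloxy)-2,2-dimethyl-3,4-dihydro-2H-chromen-3-ol | c1c(OCc2ccccc2)c3c(cc1OCc4ccccc4)OC(C)(C)[C@@H](O)C3 | intermediate
10 | (3S)-3,5,7-tris(benzyloxy)-2,2-dimethyl-3,4-dihydro-2H-chromene | c1c(OCc2ccccc2)c3c(cc1OCc4ccccc4)OC(C)(C)[C@@H](OCc5ccccc5)C3 | intermediate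
11 | (3S)-3,5,7-tris(benzyloxy)-8-bromo-2,2-dimethyl-3,4-dihydro-2H-chromene | c1c(OCc2ccccc2)c3c(c(Br)c1OCc4ccccc4)OC(C)(C)[C@@H](OCc5ccccc5)C3 | intermediate
12 | (S)-2-methylbutanoic acid | CC[C@H](C)C(=O)O | starting material
13 | (S)-2-methylbutanoyl chloride | CC[C@H](C)C(=O)Cl | intermediate (not isolated)
14 | (2S)-N-methoxy-N,2-dimethylbutanamide | CC[C@H](C)C(=O)N(C)OC | intermediate
15 | [(3S)-3,5,7-tris(benzyloxy)-2,2-dimethyl-3,4-dihydro-2H-chromen-8-yl]lithium | c1c(OCc2ccccc2)c3c(c([Li])c1OCc4ccccc4)OC(C)(C)[C@@H](OCc5ccccc5)C3 | intermediate (not isolated)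
16 | (2S)-1-[(3S)-3,5,7-tris(benzyloxy)-2,2-dimethyl-3,4-dihydro-2H-chromen-8-yl]-2-methylbutan-1-one | c1c(OCc2ccccc2)c3c(c(C(=O)[C@@H](C)CC)c1OCc4ccccc4)OC(C)(C)[C@@H](OCc5ccccc5)C3 | intermediate
17 | (2S)-1-[(3S)-3,5,7-trihydroxy-2,2-dimethyl-3,4-dihydro-2H-chromen-8-yl]-2-methylbutan-1-one | c1c(O)c2c(c(C(=O)[C@@H](C)CC)c1O)OC(C)(C)[C@@H](O)C2 | intermediate
18 | methyl 3-oxopentanoate | CCC(=O)CC(=O)OC | starting material
19 | N-methoxy-N-methylpropanamide | CCC(=O)N(C)OC | starting material
20 | sodium lithium 2,4-dianion of methyl 3-oxopentanoate | C[CH-]C(=O)[CH-]C(=O)OC.[Na+].[Li+] | intermediate (not isolated)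
21 | methyl 4-methyl-3,5-dioxoheptanoate (racemic at C4, enolised) | CCC(=O)C(C)C(=O)CC(=O)OC | intermediate
22 | 6-ethyl-4-hydroxy-5-methyl-2H-pyran-2-one | CCc1oc(=O)cc(O)c1C | intermediate
23 | 3-[(dimethylamino)methyl]-6-ethyl-4-hydroxy-5-methyl-2H-pyran-2-one | CCc1oc(=O)c(CN(C)C)c(O)c1C | intermediate (not isolated)
24 | 6-ethyl-5-methyl-3-methylidene-2H-pyran-2,4(3H)-dione | CCC1=C(C)C(=O)C(=C)C(=O)O1 | intermediate (not isolated)
25 | 3-{[(3S)-3,5,7-trihydroxy-2,2-dimethyl-8-[(2S)-2-methylbutanoyl]-3,4-dihydro-2H-chromen-6-yl]methyl}-6-ethyl-4-hydroxy-5-methyl-2H-pyran-2-one (CNP0361212.1) | CCc1oc(=O)c(Cc2c(O)c3c(c(C(=O)[C@@H](C)CC)c2O)OC(C)(C)[C@@H](O)C3)c(O)c1C | target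

## Step count and least certain steps

Total: 15 steps. Longest linear sequence: 12 steps (steps 1–9, 11, 12 and 15, from 1). Steps 10, 13 and 14 prepare the two side fragments.

**Step 5 (key step, proposed new method).**
- What may go wrong: the roles of the two aldehydes may be reversed. The carbene would then add to the alkyl aldehyde, and that Breslow intermediate would either attack the aryl aldehyde, giving the regioisomeric ketol, or expel the aryloxide in a beta-elimination that cuts the tether.
- The doubly ortho-substituted aryl aldehyde may also form its Breslow intermediate too slowly, and base-mediated enolisation of the secondary ketol may erode the enantiomeric purity.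
- Fallback (known chemistry): it sets out from 6 and comes back at 9, replacing steps 5–7 by three operations.
- Intramolecular McMurry coupling of 6 with low-valent titanium (TiCl4, Zn, pyridine, THF, reflux) joins the same two carbons as an alkene and gives 5,7-bis(benzyloxy)-2,2-dimethyl-2H-chromene F1.
- Jacobsen epoxidation of F1 (NaOCl, 4-phenylpyridine N-oxide, CH2Cl2, 0 °C) uses the (S,S) salen complex of trivalent manganese, [N,N'-bis(3,5-di-tert-butylsalicylidene)-1,2-cyclohexanediaminato]manganese chloride, C36H52ClMnN2O2. This is the antipode expected, by analogy with simple 2,2-dimethylchromenes, to give (3S,4S)-5,7-bis(benzyloxy)-3,4-epoxy-2,2-dimethylchroman F2.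
- The labile F2 is reduced without purification with LiAlH4 in THF at 0 °C. Hydride enters at the benzylic C4, because C3 is neopentyl-like and blocked, and the C3–O bond is kept, giving 9.

**Step 11.**
- What may go wrong: the hindered aryllithium 15, flanked by two oxygens, may deprotonate the alpha-branched amide 14 instead of adding to it. That would lead to protonation of the arene and loss of material. n-Butylation of 15 by the bromobutane formed in the exchange is a second possible loss.
- Fallback: it sets out from 11 and comes back at 16. 15 is generated as before and added at −78 °C to the more electrophilic (S)-2-methylbutanal F3. F3 is made immediately before use from commercial (S)-2-methylbutan-1-ol with TEMPO and PhI(OAc)2, so that its labile centre has no time to erode.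
- The resulting (2S)-1-[(3S)-3,5,7-tris(benzyloxy)-2,2-dimethyl-3,4-dihydro-2H-chromen-8-yl]-2-methylbutan-1-ol F4 (both carbinol epimers) is oxidised with Dess–Martin periodinane in CH2Cl2 to 16.

**Step 15.**
- What may go wrong: the one-carbon unit may be redistributed by retro-Mannich exchange, leading to symmetric methylene-bridged dimers of either half. O-alkylation of 17 and air oxidation of the free acylphloroglucinol are further possible losses.
- Fallback: it sets out from 17 and comes back at 25 with the roles of the partners exchanged. 17 is aminomethylated at C6, its only free arene carbon, with Eschenmoser's salt in CH2Cl2 at 0 °C. This gives (2S)-1-[(3S)-6-[(dimethylamino)methyl]-3,5,7-trihydroxy-2,2-dimethyl-3,4-dihydro-2H-chromen-8-yl]-2-methylbutan-1-one F5.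
- F5 is heated with an excess of 22 in dioxane. It loses dimethylamine to an ortho-quinone methide, which is trapped by C3 of the pyranone to give 25.

**Step 7.**
- What may go wrong: the C4 cation may be intercepted by the electron-rich arene of a second molecule, giving oligomers, instead of by the silane. A 1,2-hydride shift from C3 to the chroman-3-one would destroy the stereocentre, and the acid may cleave aryl benzyl ethers.
- Fallback: it sets out from 8 and comes back at 9 by a radical route. 8 is converted with 1,1'-thiocarbonyldiimidazole (toluene, 80 °C) into the cyclic thionocarbonate (3S)-5,7-bis(benzyloxy)-2,2-dimethyl-3,4-dihydro-2H-chromene-3,4-diyl thiocarbonate F6 (both C4 epimers).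
- Treatment of F6 with n-Bu3SnH and AIBN in toluene at 90 °C fragments it towards the more stable benzylic C4 radical, which is reduced. Mild basic methanolysis of the residual O3 thiocarbonate then gives 9 with C3 untouched.

## Further compounds

F1 | step 5 | 5,7-bis(benzyloxy)-2,2-dimethyl-2H-chromene | CC1(C)C=Cc2c(OCc3ccccc3)cc(OCc3ccccc3)cc2O1
F2 | step 5 | (3S,4S)-5,7-bis(benzyloxy)-3,4-epoxy-2,2-dimethylchroman | c1c(OCc2ccccc2)c3c(cc1OCc4ccccc4)OC(C)(C)[C@H]5O[C@H]53
F3 | step 11 | (S)-2-methylbutanal | CC[C@H](C)C=O
F4 | step 11 | (2S)-1-[(3S)-3,5,7-tris(benzyloxy)-2,2-dimethyl-3,4-dihydro-2H-chromen-8-yl]-2-methylbutan-1-ol (both carbinol epimers) | c1c(OCc2ccccc2)c3c(c(C(O)[C@@H](C)CC)c1OCc4ccccc4)OC(C)(C)[C@@H](OCc5ccccc5)C3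
F5 | step 15 | (2S)-1-[(3S)-6-[(dimethylamino)methyl]-3,5,7-trihydroxy-2,2-dimethyl-3,4-dihydro-2H-chromen-8-yl]-2-methylbutan-1-one | CN(C)Cc1c(O)c2c(c(C(=O)[C@@H](C)CC)c1O)OC(C)(C)[C@@H](O)C2
F6 | step 7 | (3S)-5,7-bis(benzyloxy)-2,2-dimethyl-3,4-dihydro-2H-chromene-3,4-diyl thiocarbonate (cyclic thionocarbonate, both C4 epimers) | c1c(OCc2ccccc2)c3c(cc1OCc4ccccc4)OC(C)(C)[C@H]5OC(=S)OC53
A1 | alternative 1 | 3-{[(3S)-5,7-bis(benzyloxy)-3-[(tert-butyldimethylsilyl)oxy]-2,2-dimethyl-8-[(2S)-2-methylbutanoyl]-3,4-dihydro-2H-chromen-6-yl]methyl}-6-ethyl-4-hydroxy-5-methyl-2H-pyran-2-one | CCc1oc(=O)c(Cc2c(OCc3ccccc3)c4c(c(C(=O)[C@@H](C)CC)c2OCc5ccccc5)OC(C)(C)[C@@H](O[Si](C)(C)C(C)(C)C)C4)c(O)c1C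
A2 | alternative 1 | 2-{[(3S)-5,7-bis(benzyloxy)-3-[(tert-butyldimethylsilyl)oxy]-2,2-dimethyl-8-[(2S)-2-methylbutanoyl]-3,4-dihydro-2H-chromen-6-yl]methyl}propanedioyl dichloride | ClC(=O)C(Cc1c(OCc2ccccc2)c3c(c(C(=O)[C@@H](C)CC)c1OCc4ccccc4)OC(C)(C)[C@@H](O[Si](C)(C)C(C)(C)C)C3)C(Cl)=O
A3 | alternative 1 | (Z)-3-[(trimethylsilyl)oxy]pent-2-ene | C/C=C(/CC)O[Si](C)(C)C
A4 | alternative 2 | 5-(benzyloxy)-2-(3-methylbut-2-en-1-yl)-3-[(triisopropylsilyl)oxy]phenol | Oc1cc(OCc2ccccc2)cc(O[Si](C(C)C)(C(C)C)C(C)C)c1CC=C(C)C
A5 | alternative 2 | 3-(benzyloxy)cyclobut-2-en-1-one | O=C1C=C(OCc2ccccc2)C1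
A6 | alternative 2 | triisopropyl[(5-methylhex-4-en-1-yn-1-yl)oxy]silane | CC(C)=CCC#CO[Si](C(C)C)(C(C)C)C(C)C
A7 | alternative 3 | (2S)-1-[(3S)-5-(benzyloxy)-3,7-dihydroxy-2,2-dimethyl-3,4-dihydro-2H-chromen-8-yl]-2-methylbutan-1-one | c1c(OCc2ccccc2)c3c(c(C(=O)[C@@H](C)CC)c1O)OC(C)(C)[C@@H](O)C3
A8 | alternative 3 | (2S)-1-[4-(benzyloxy)-3-{[(2S)-3,3-dimethyloxiran-2-yl]methyl}-2,6-dihydroxyphenyl]-2-methylbutan-1-one | CC[C@H](C)C(=O)c1c(O)cc(OCc2ccccc2)c(C[C@@H]2OC2(C)C)c1O
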